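**Assumption:** Albanin A has no stereocentres and its C2–C1′ aryl axis rotates freely, so it is achiral; "single enantiomer" is moot and no stereocontrol is needed.

## Retrosynthetic overview

1. Albanin A (11) ⇐ tetra-MOM ether 10; the four acetals are cleaved in the last step.
2. Key disconnection: the pyranone C ring is cut at both C4–C3 and O1–C2, giving salicylaldehyde 9 and internal skipped enyne 7. In the forward sense this is a Rh-catalysed oxidative aldehyde C–H/phenol O–H annulation that installs the C2 aryl and C3 prenyl groups in one step. This replaces the usual Baker–Venkataraman/chalcone route followed by C3 prenylation.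
3. Enyne 7 ⇐ aryl alkyne 5 + prenyl bromide (copper acetylide allylation); 5 ⇐ 2,4-dihydroxybenzaldehyde (MOM protection, then Ohira–Bestmann).
4. Salicylaldehyde 9 ⇐ 2,4,6-trihydroxybenzaldehyde by selective bis-MOM protection.
5. Ring order: the A and B rings are bought; only the C ring is built, in the key step.

## Route

**Step 1**
Reactants: 1, 2,4-dihydroxybenzaldehyde; 2, chloromethyl methyl ether (MOMCl)
Product: 3, 2,4-bis(methoxymethoxy)benzaldehyde
Conditions: NaH (2.5 equiv), MOMCl (2.5 equiv), DMF, 0 °C → rt
Reagents that add atoms: MOMCl, COCCl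
Why: Williamson-type O-alkylation of the bis-phenoxide; full deprotonation with NaH overrides the H-bond of the ortho-OH so both phenols are protected.

**Step 2**
Reactants: 3, 2,4-bis(methoxymethoxy)benzaldehyde; 4, dimethyl (1-diazo-2-oxopropyl)phosphonate (Ohira–Bestmann reagent)
Product: 5, 1-ethynyl-2,4-bis(methoxymethoxy)benzene
Conditions: 4 (1.3 equiv), K2CO3, MeOH, rt
Reagents that add atoms: Ohira–Bestmann reagent, CC(=O)C(=[N+]=[N-])P(=O)(OC)OC (supplies the terminal alkyne carbon)
Why: Seyferth–Gilbert homologation (Ohira–Bestmann variant) converts the aryl aldehyde to the terminal alkyne under mild base that MOM ethers tolerate.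

**Step 3**
Reactants: 5, 1-ethynyl-2,4-bis(methoxymethoxy)benzene; 6, prenyl bromide (1-bromo-3-methylbut-2-ene)
Product: 7, 1-(5-methylhex-4-en-1-yn-1-yl)-2,4-bis(methoxymethoxy)benzene (aryl–C≡C–CH2–CH=CMe2)
Conditions: CuI (0.5 equiv), NaI, K2CO3, prenyl bromide (1.3 equiv), DMF, rt
Reagents that add atoms: prenyl bromide, CC(C)=CCBr
Why: Copper acetylide allylic substitution; attack at the unhindered primary (α) carbon of the prenyl halide gives the linear 1,4-enyne, and the weak base avoids isomerisation to the allene.

**Step 4**
Reactants: 8, 2,4,6-trihydroxybenzaldehyde; 2, MOMCl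
Product: 9, 2-hydroxy-4,6-bis(methoxymethoxy)benzaldehyde
Conditions: MOMCl (2.1 equiv), i-Pr2NEt (2.5 equiv), CH2Cl2, 0 °C
Reagents that add atoms: MOMCl, COCCl
Why: Selective O-alkylation; after the first ortho-OH is capped, the remaining ortho-OH is locked in a hydrogen bond to the aldehyde and is not alkylated with limited reagent and amine base at 0 °C.

**Step 5 (key step)**
Reactants: 9, 2-hydroxy-4,6-bis(methoxymethoxy)benzaldehyde; 7, 1-(5-methylhex-4-en-1-yn-1-yl)-2,4-bis(methoxymethoxy)benzene (1.2 equiv)
Product: 10, 2-[2,4-bis(methoxymethoxy)phenyl]-5,7-bis(methoxymethoxy)-3-(3-methylbut-2-en-1-yl)-4H-chromen-4-one (tetra-MOM albanin A)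
Conditions: [RhCl(cod)]2 (2 mol %), 1,2,3,4-tetraphenylcyclopentadiene (8 mol %), Cu(OAc)2·H2O (2 equiv), o-xylene, 130 °C, N2
Reagents that add atoms: none (both partners are listed reactants; two H are lost to the oxidant)
Why: Rh-catalysed oxidative C–H annulation of a salicylaldehyde with an internal alkyne: phenoxide-directed aldehyde C–H cleavage gives an acyl-rhodacycle, the alkyne inserts with the aryl-bearing carbon on Rh and the CH2-prenyl carbon on the acyl carbon, and C–O reductive elimination closes the ring as the 2-aryl-3-alkyl chromone, with Cu(II) reoxidising Rh; the reaction class is known, but this hindered, skipped-enyne pairing is an untested extension.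

**Step 6**
Reactants: 10, tetra-MOM albanin A
Product: 11, Albanin A, 2-(2,4-dihydroxyphenyl)-5,7-dihydroxy-3-(3-methylbut-2-en-1-yl)-4H-chromen-4-one
Conditions: 3 M aq. HCl/MeOH (1:4), 50 °C, 2–3 h, monitored and stopped at full conversion
Reagents that add atoms: none
Why: Acid-catalysed acetal solvolysis removes all four MOM groups; the C3 prenyl group has no ortho phenol to form a chroman, so it survives brief dilute acid.

## Compound list

1 | 2,4-dihydroxybenzaldehyde | O=Cc1ccc(O)cc1O | starting material
2 | chloromethyl methyl ether (MOMCl) | COCCl | starting material (reagent)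
3 | 2,4-bis(methoxymethoxy)benzaldehyde | O=Cc1ccc(OCOC)cc1OCOC | intermediate
4 | dimethyl (1-diazo-2-oxopropyl)phosphonate | CC(=O)C(=[N+]=[N-])P(=O)(OC)OC | starting material (reagent)
5 | 1-ethynyl-2,4-bis(methoxymethoxy)benzene | C#Cc1ccc(OCOC)cc1OCOC | intermediate
6 | prenyl bromide | CC(C)=CCBr | starting material
7 | 1-(5-methylhex-4-en-1-yn-1-yl)-2,4-bis(methoxymethoxy)benzene | CC(C)=CCC#Cc1ccc(OCOC)cc1OCOC | intermediate
8 | 2,4,6-trihydroxybenzaldehyde | O=Cc1c(O)cc(O)cc1O | starting material
9 | 2-hydroxy-4,6-bis(methoxymethoxy)benzaldehyde | O=Cc1c(O)cc(OCOC)cc1OCOC | intermediate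
10 | tetra-MOM albanin A | CC(C)=CCc1c(-c2ccc(OCOC)cc2OCOC)oc2cc(OCOC)cc(OCOC)c2c1=O | intermediate
11 | Albanin A | CC(C)=CCc1c(-c2ccc(O)cc2O)oc2cc(O)cc(O)c2c1=O | target

## Summary

Total steps: 6. Longest linear sequence: 5 (steps 1 → 2 → 3 → 5 → 6); step 4 is a one-step convergent branch.

Steps most likely to fail:

1. **Step 5 (Rh annulation).** Risks are the hindered 6-alkoxy salicylaldehyde, the ortho-substituted aryl alkyne, decarbonylation, and isomerisation of the skipped enyne at 130 °C. Fallback: an ynone route. Add the lithium acetylide of 5 to 2,4,6-tris(methoxymethoxy)benzaldehyde, oxidise with MnO2, cyclise 6-endo with loss of one ortho-MOM to the protected flavone, iodinate C3, and Stille-couple with tributyl(prenyl)stannane.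
2. **Step 3 (Cu prenylation).** Risks are α/γ regioselectivity and the base-sensitive doubly activated CH2. Fallback: build the prenyl group after the ring. Use aryl–C≡C–CH2OTBS in the annulation, convert the 3-CH2OTBS to 3-CH2Br, and finish with an sp3–sp2 Suzuki coupling with 2-methylprop-1-enylboronic acid pinacol ester.
3. **Step 6 (global MOM removal).** Risk is hydration or cyclisation of the prenyl olefin under acid. Fallback: change the protecting-group strategy to TIPS ethers throughout, so the final unveiling uses buffered fluoride (TBAF/AcOH) instead of acid.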